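## Retrosynthetic overview

1. The target comes from a (1(10)E,4Z)-germacradienolide by late peracid epoxidation of C1=C10, C3 benzoylation, and reagent-controlled reduction of a C3 enone.
2. The trans γ-lactone, the C6 stereocentre and the C8 epoxyangelate are made together from a macrocyclic β-hydroxy Z-enedione by Evans–Tishchenko reduction with an epoxy aldehyde, followed by lactonisation.
3. The Z-enedione (C3 to C6) is unmasked by singlet-oxygen dearomatisation of a 2,5-bridged 3-methylfuran, a [6](2,5)furanophane. This is the key step.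
4. The furanophane (the ten-membered carbocycle) is closed at C7–C8 by an enantioselective intramolecular chromium-mediated 2-(methoxycarbonyl)allylation, which sets C7 and C8 and brings in the α-methylene acrylate.
5. Ring order: furan (bought) → ten-membered carbocycle → furan opened → γ-lactone → oxirane. The precursor comes from methyl 3-methyl-2-furoate by carboalumination/cross-coupling, C5 formylation and Baylis–Hillman/bromide chemistry.

Convention: germacrane numbering is used in the explanations (ring C1–C10; C11, C12, C13 are the lactone carbons; C14 on C10; C15 on C4).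

Assumption: the chiral chromium catalyst of step 9 induces in the same sense as in intermolecular 2-(alkoxycarbonyl)allylations; the ligand antipode that gives (7R,8R)-14 is the one used.

## Route

Step 1
Reactants: 1 methyl 3-methylfuran-2-carboxylate
Product: 2 (3-methylfuran-2-yl)methanol
Conditions: LiAlH4, Et2O, 0 °C
Reagents that add atoms: none
Why: Hydride reduction of the ester to the furfuryl alcohol; the furan is inert and no stereocentre is involved.

Step 2
Reactants: 2 (3-methylfuran-2-yl)methanol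
Product: 3 2-(chloromethyl)-3-methylfuran
Conditions: SOCl2, pyridine, Et2O, −20 °C; cold ether solution used at once
Reagents that add atoms: thionyl chloride O=S(Cl)Cl
Why: Chlorodehydroxylation through the chlorosulfite (the classical furfuryl chloride preparation); the labile chloride is not stored.

Step 3
Reactants: 3 2-(chloromethyl)-3-methylfuran, 4 tert-butyl(but-3-yn-1-yloxy)dimethylsilane
Product: 6 tert-butyldimethyl{[(3E)-3-methyl-5-(3-methylfuran-2-yl)pent-3-en-1-yl]oxy}silane, via alkenylalane 5 (not isolated)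
Conditions: 4, Me3Al, Cp2ZrCl2 (20 mol %), CH2Cl2, 23 °C; then 3, Pd(PPh3)4 (5 mol %), THF, 0 → 23 °C
Reagents that add atoms: trimethylaluminium C[Al](C)C
Why: Negishi zirconium-catalysed carboalumination adds Me and Al syn across the terminal alkyne (Al at the terminus), which fixes the E trisubstituted C1=C10 olefin, and the alkenylalane then cross-couples with the furfuryl chloride under zerovalent palladium catalysis with retention of geometry.

Step 4
Reactants: 6 tert-butyldimethyl{[(3E)-3-methyl-5-(3-methylfuran-2-yl)pent-3-en-1-yl]oxy}silane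
Product: 7 5-[(2E)-5-(tert-butyldimethylsilyloxy)-3-methylpent-2-en-1-yl]-4-methylfuran-2-carbaldehyde
Conditions: n-BuLi, THF, −78 → 0 °C; DMF, −78 °C; aq. NH4Cl
Reagents that add atoms: N,N-dimethylformamide CN(C)C=O
Why: Kinetic α-lithiation of the furan at its only free α-position, then formylation with DMF.

Step 5
Reactants: 7 5-[(2E)-5-(tert-butyldimethylsilyloxy)-3-methylpent-2-en-1-yl]-4-methylfuran-2-carbaldehyde, 8 methyl acrylate
Product: 9 methyl 2-[{5-[(2E)-5-(tert-butyldimethylsilyloxy)-3-methylpent-2-en-1-yl]-4-methylfuran-2-yl}(hydroxy)methyl]prop-2-enoate (racemic carbinol)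
Conditions: methyl acrylate (neat, excess), DABCO, 23 °C
Reagents that add atoms: none
Why: Morita–Baylis–Hillman reaction of the furfural-type aldehyde; the carbinol centre is racemic and is erased in step 6.

Step 6
Reactants: 9 methyl 2-[{5-[(2E)-5-(tert-butyldimethylsilyloxy)-3-methylpent-2-en-1-yl]-4-methylfuran-2-yl}(hydroxy)methyl]prop-2-enoate
Product: 10 methyl (2Z)-2-(bromomethyl)-3-{5-[(2E)-5-(tert-butyldimethylsilyloxy)-3-methylpent-2-en-1-yl]-4-methylfuran-2-yl}prop-2-enoate
Conditions: PBr3, Et2O, −10 °C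
Reagents that add atoms: phosphorus tribromide BrP(Br)Br
Why: Allylic bromination with SN2′ transposition of the Baylis–Hillman alcohol gives the conjugated (Z)-2-(bromomethyl)acrylate, the preferred isomer with furyl trans to the ester.

Step 7
Reactants: 10 methyl (2Z)-2-(bromomethyl)-3-{5-[(2E)-5-(tert-butyldimethylsilyloxy)-3-methylpent-2-en-1-yl]-4-methylfuran-2-yl}prop-2-enoate
Product: 11 methyl (2Z)-2-(bromomethyl)-3-{5-[(2E)-5-hydroxy-3-methylpent-2-en-1-yl]-4-methylfuran-2-yl}prop-2-enoate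
Conditions: HF·pyridine, THF, 0 °C
Reagents that add atoms: none
Why: Silyl ether cleavage by buffered HF, which is too weakly nucleophilic to displace the allylic bromide and leaves the furan intact.

Step 8
Reactants: 11 methyl (2Z)-2-(bromomethyl)-3-{5-[(2E)-5-hydroxy-3-methylpent-2-en-1-yl]-4-methylfuran-2-yl}prop-2-enoate
Product: 12 methyl (2Z)-2-(bromomethyl)-3-{4-methyl-5-[(2E)-3-methyl-5-oxopent-2-en-1-yl]furan-2-yl}prop-2-enoate
Conditions: Dess–Martin periodinane, NaHCO3, CH2Cl2, 0 °C; used at once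
Reagents that add atoms: none
Why: Dess–Martin oxidation under buffered, base-free conditions so that the β,γ-unsaturated aldehyde does not move into conjugation.

Step 9
Reactants: 12 methyl (2Z)-2-(bromomethyl)-3-{4-methyl-5-[(2E)-3-methyl-5-oxopent-2-en-1-yl]furan-2-yl}prop-2-enoate
Product: 14 methyl 2-[(3E,6R,7R)-6-hydroxy-4,10-dimethyl-11-oxabicyclo[6.2.1]undeca-1(10),3,8-trien-7-yl]prop-2-enoate, via TMS ether 13 (not isolated)
Conditions: CrCl2 (20 mol %), 3,6-di-tert-butyl-1,8-bis[(4S)-4-isopropyl-4,5-dihydrooxazol-2-yl]-9H-carbazole (24 mol %), Mn powder, TMSCl, THF (2 mM, syringe pump), 23 °C; then aq. citric acid, 0 °C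
Reagents that add atoms: none
Why: Intramolecular Nozaki–Hiyama–Kishi-type 2-(alkoxycarbonyl)allylation, in which the allylchromium (furyl cis to CH2Cr, fixed by the ester) adds at its γ-carbon through a closed Zimmerman–Traxler chair to give the syn C7/C8 pair, and the chiral bis(oxazoline) chromium complex selects the aldehyde face to give (7R,8R); chromium-mediated closure of a 2,5-furanophane with a six-carbon bridge has precedent, high dilution suppresses oligomers, and the mild acidic work-up keeps the hydroxy methyl ester open.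

Step 10
Reactants: 15 (2Z)-2-methylbut-2-enoic acid (angelic acid)
Product: 16 (2Z)-2-methylbut-2-en-1-ol
Conditions: LiAlH4, Et2O, 0 °C
Reagents that add atoms: none
Why: Hydride reduction of the acid to the allylic alcohol, which leaves the Z trisubstituted olefin untouched.

Step 11
Reactants: 16 (2Z)-2-methylbut-2-en-1-ol
Product: 17 [(2R,3S)-2,3-dimethyloxiran-2-yl]methanol
Conditions: Ti(OiPr)4, D-(−)-diethyl tartrate, t-BuOOH, 4 Å MS, CH2Cl2, −20 °C
Reagents that add atoms: tert-butyl hydroperoxide CC(C)(C)OO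
Why: Sharpless asymmetric epoxidation; D-(−)-tartrate delivers oxygen to the face that gives the (2R,3S) epoxy alcohol, and the Z geometry becomes the cis relationship between the carbinol carbon and the 3-methyl group.

Step 12
Reactants: 17 [(2R,3S)-2,3-dimethyloxiran-2-yl]methanol
Product: 18 (2S,3S)-2,3-dimethyloxirane-2-carbaldehyde
Conditions: Dess–Martin periodinane, NaHCO3, CH2Cl2, 0 °C; kept as a solution
Reagents that add atoms: none
Why: Dess–Martin oxidation to the α-quaternary epoxy aldehyde, which cannot epimerise (the C2 descriptor changes from R to S only through CIP priorities).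

Step 13
Reactants: 14 methyl 2-[(3E,6R,7R)-6-hydroxy-4,10-dimethyl-11-oxabicyclo[6.2.1]undeca-1(10),3,8-trien-7-yl]prop-2-enoate, 18 (2S,3S)-2,3-dimethyloxirane-2-carbaldehyde
Product: 22 (3aR,4R,6E,10Z,11aR)-6,10-dimethyl-3-methylidene-2,9-dioxo-2,3,3a,4,5,8,9,11a-octahydrocyclodeca[b]furan-4-yl (2S,3S)-2,3-dimethyloxirane-2-carboxylate, via furan endoperoxide 19 (not isolated), via Z-enedione 20 (not isolated), via hydroxy ester 21 (not isolated)
Conditions: O2, hν, tetraphenylporphyrin (cat.), CH2Cl2, −78 °C; Me2S, −78 → 0 °C; aqueous wash, solvent swap; then SmI2 (30 mol %, first aged with 18 (5 equiv) until the blue colour of divalent samarium fades), THF, −10 → 23 °C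
Reagents that add atoms: dioxygen O=O
Why: Singlet oxygen adds [4+2] to the strained, electron-rich trialkylfuran far faster than it reacts with the trisubstituted olefin in an ene reaction, and Me2S cleaves the endoperoxide to the ring-locked Z-enedione (furan dearomatisation); an Evans–Tishchenko reduction then transfers the formyl hydride of the C8 hemiacetal of 18 to C6 through a samarium-bound six-membered chair, which sets the 1,3-anti C6 alcohol (6R), leaves C8 as the epoxyangelate, and lets the C6 alkoxide close the trans γ-lactone on the methyl ester.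

Step 14
Reactants: 22 (3aR,4R,6E,10Z,11aR)-6,10-dimethyl-3-methylidene-2,9-dioxo-2,3,3a,4,5,8,9,11a-octahydrocyclodeca[b]furan-4-yl (2S,3S)-2,3-dimethyloxirane-2-carboxylate
Product: 23 (3aR,4R,6E,9S,10Z,11aR)-9-hydroxy-6,10-dimethyl-3-methylidene-2-oxo-2,3,3a,4,5,8,9,11a-octahydrocyclodeca[b]furan-4-yl (2S,3S)-2,3-dimethyloxirane-2-carboxylate
Conditions: (R)-2-methyl-CBS-oxazaborolidine, catecholborane, toluene, −78 °C
Reagents that add atoms: none
Why: Corey–Bakshi–Shibata reduction in which the fully substituted alkenyl carbon C4 acts as the large group, so the (R)-oxazaborolidine delivers hydride to give the (3S) allylic alcohol, while catecholborane at −78 °C spares the α-methylene lactone, the esters and the olefins.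

Step 15
Reactants: 23 (3aR,4R,6E,9S,10Z,11aR)-9-hydroxy-6,10-dimethyl-3-methylidene-2-oxo-2,3,3a,4,5,8,9,11a-octahydrocyclodeca[b]furan-4-yl (2S,3S)-2,3-dimethyloxirane-2-carboxylate, 24 benzoyl chloride
Product: 25 (3aR,4R,6E,9S,10Z,11aR)-4-{[(2S,3S)-2,3-dimethyloxirane-2-carbonyl]oxy}-6,10-dimethyl-3-methylidene-2-oxo-2,3,3a,4,5,8,9,11a-octahydrocyclodeca[b]furan-9-yl benzoate
Conditions: 24, pyridine, DMAP (cat.), CH2Cl2, 0 °C
Reagents that add atoms: none
Why: DMAP-catalysed acylation of the only free hydroxyl, with retention at C3.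

Step 16
Reactants: 25 (3aR,4R,6E,9S,10Z,11aR)-4-{[(2S,3S)-2,3-dimethyloxirane-2-carbonyl]oxy}-6,10-dimethyl-3-methylidene-2-oxo-2,3,3a,4,5,8,9,11a-octahydrocyclodeca[b]furan-9-yl benzoate
Product: 26 CNP0324463.3, (1R,3S,6R,7R,8R,10R)-3-benzoyloxy-8-[(2S,3S)-2,3-dimethyloxirane-2-carbonyloxy]-1,10-epoxygermacra-4Z,11(13)-dien-12,6-olide
Conditions: mCPBA, NaHCO3, CH2Cl2, 0 °C
Reagents that add atoms: 3-chloroperoxybenzoic acid OOC(=O)c1cccc(Cl)c1
Why: Prilezhaev epoxidation of the isolated trisubstituted C1=C10 olefin, which is far more nucleophilic than C4=C5 (flanked by two acyloxy-bearing carbons) and the α-methylene lactone; the peracid attacks the outer face of the E-olefin in the ring conformer with C14 on the β-face, giving the trans 1β,10α (1R,10R) epoxide.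

## Compound list

1 | methyl 3-methylfuran-2-carboxylate | COC(=O)c1occc1C | starting material
2 | (3-methylfuran-2-yl)methanol | Cc1ccoc1CO | intermediate
3 | 2-(chloromethyl)-3-methylfuran | Cc1ccoc1CCl | intermediate
4 | tert-butyl(but-3-yn-1-yloxy)dimethylsilane | C#CCCO[Si](C)(C)C(C)(C)C | starting material
5 | dimethyl[(1E)-4-(tert-butyldimethylsilyloxy)-2-methylbut-1-en-1-yl]alane | C[Al](C)/C=C(\C)CCO[Si](C)(C)C(C)(C)C | intermediate
6 | tert-butyldimethyl{[(3E)-3-methyl-5-(3-methylfuran-2-yl)pent-3-en-1-yl]oxy}silane | Cc1ccoc1C/C=C(\C)CCO[Si](C)(C)C(C)(C)C | intermediate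
7 | 5-[(2E)-5-(tert-butyldimethylsilyloxy)-3-methylpent-2-en-1-yl]-4-methylfuran-2-carbaldehyde | O=Cc1cc(C)c(C/C=C(\C)CCO[Si](C)(C)C(C)(C)C)o1 | intermediate
8 | methyl acrylate | C=CC(=O)OC | starting material
9 | methyl 2-[{5-[(2E)-5-(tert-butyldimethylsilyloxy)-3-methylpent-2-en-1-yl]-4-methylfuran-2-yl}(hydroxy)methyl]prop-2-enoate (racemic) | C=C(C(=O)OC)C(O)c1cc(C)c(C/C=C(\C)CCO[Si](C)(C)C(C)(C)C)o1 | intermediate
10 | methyl (2Z)-2-(bromomethyl)-3-{5-[(2E)-5-(tert-butyldimethylsilyloxy)-3-methylpent-2-en-1-yl]-4-methylfuran-2-yl}prop-2-enoate | COC(=O)/C(CBr)=C/c1cc(C)c(C/C=C(\C)CCO[Si](C)(C)C(C)(C)C)o1 | intermediate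
11 | methyl (2Z)-2-(bromomethyl)-3-{5-[(2E)-5-hydroxy-3-methylpent-2-en-1-yl]-4-methylfuran-2-yl}prop-2-enoate | COC(=O)/C(CBr)=C/c1cc(C)c(C/C=C(\C)CCO)o1 | intermediate
12 | methyl (2Z)-2-(bromomethyl)-3-{4-methyl-5-[(2E)-3-methyl-5-oxopent-2-en-1-yl]furan-2-yl}prop-2-enoate | COC(=O)/C(CBr)=C/c1cc(C)c(C/C=C(\C)CC=O)o1 | intermediate
13 | methyl 2-[(3E,6R,7R)-4,10-dimethyl-6-(trimethylsilyloxy)-11-oxabicyclo[6.2.1]undeca-1(10),3,8-trien-7-yl]prop-2-enoate | C=C(C(=O)OC)[C@H]1c2cc(C)c(o2)C/C=C(\C)C[C@H]1O[Si](C)(C)C | intermediate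
14 | methyl 2-[(3E,6R,7R)-6-hydroxy-4,10-dimethyl-11-oxabicyclo[6.2.1]undeca-1(10),3,8-trien-7-yl]prop-2-enoate (the [6](2,5)furanophane) | C=C(C(=O)OC)[C@H]1c2cc(C)c(o2)C/C=C(\C)C[C@H]1O | intermediate
15 | (2Z)-2-methylbut-2-enoic acid (angelic acid) | C/C=C(/C)C(=O)O | starting material
16 | (2Z)-2-methylbut-2-en-1-ol | C/C=C(/C)CO | intermediate
17 | [(2R,3S)-2,3-dimethyloxiran-2-yl]methanol | OC[C@@]1(C)O[C@H]1C | intermediate
18 | (2S,3S)-2,3-dimethyloxirane-2-carbaldehyde | O=C[C@@]1(C)O[C@H]1C | intermediate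
19 | furan 1,4-endoperoxide of 14 (2,3,7-trioxabicyclo[2.2.1]hept-5-ene across C3 and C6; both facial isomers) | C=C(C(=O)OC)[C@H]1C23OOC(O2)(C(C)=C3)C/C=C(\C)C[C@H]1O | intermediate
20 | methyl 2-[(1R,2R,4E,8Z)-2-hydroxy-4,8-dimethyl-7,10-dioxocyclodeca-4,8-dien-1-yl]prop-2-enoate | C=C(C(=O)OC)[C@H]1C(=O)/C=C(/C)C(=O)C/C=C(\C)C[C@H]1O | intermediate
21 | methyl 2-[(1S,2R,4E,8Z,10R)-2-{[(2S,3S)-2,3-dimethyloxirane-2-carbonyl]oxy}-10-hydroxy-4,8-dimethyl-7-oxocyclodeca-4,8-dien-1-yl]prop-2-enoate | C=C(C(=O)OC)[C@H]1[C@H](O)/C=C(/C)C(=O)C/C=C(\C)C[C@H]1OC(=O)[C@@]2(C)O[C@H]2C | intermediate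
22 | (3aR,4R,6E,10Z,11aR)-6,10-dimethyl-3-methylidene-2,9-dioxo-2,3,3a,4,5,8,9,11a-octahydrocyclodeca[b]furan-4-yl (2S,3S)-2,3-dimethyloxirane-2-carboxylate | C=C1C(=O)O[C@@H]2/C=C(/C)C(=O)C/C=C(\C)C[C@@H](OC(=O)[C@@]3(C)O[C@H]3C)[C@@H]12 | intermediate
23 | (3aR,4R,6E,9S,10Z,11aR)-9-hydroxy-6,10-dimethyl-3-methylidene-2-oxo-2,3,3a,4,5,8,9,11a-octahydrocyclodeca[b]furan-4-yl (2S,3S)-2,3-dimethyloxirane-2-carboxylate | C=C1C(=O)O[C@@H]2/C=C(/C)[C@@H](O)C/C=C(\C)C[C@@H](OC(=O)[C@@]3(C)O[C@H]3C)[C@@H]12 | intermediate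
24 | benzoyl chloride | O=C(Cl)c1ccccc1 | starting material
25 | (3aR,4R,6E,9S,10Z,11aR)-4-{[(2S,3S)-2,3-dimethyloxirane-2-carbonyl]oxy}-6,10-dimethyl-3-methylidene-2-oxo-2,3,3a,4,5,8,9,11a-octahydrocyclodeca[b]furan-9-yl benzoate | C=C1C(=O)O[C@@H]2/C=C(/C)[C@@H](OC(=O)c3ccccc3)C/C=C(\C)C[C@@H](OC(=O)[C@@]3(C)O[C@H]3C)[C@@H]12 | intermediate
26 | CNP0324463.3, (1R,3S,6R,7R,8R,10R)-3-benzoyloxy-8-[(2S,3S)-2,3-dimethyloxirane-2-carbonyloxy]-1,10-epoxygermacra-4Z,11(13)-dien-12,6-olide | C=C1C(=O)O[C@@H]2/C=C(/C)[C@@H](OC(=O)c3ccccc3)C[C@H]3O[C@]3(C)C[C@@H](OC(=O)[C@@]3(C)O[C@H]3C)[C@@H]12 | target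

## Step count and risks

Total step count: 16. Longest linear sequence: 13 steps (steps 1–9 and 13–16, from 1 to 26); the epoxy aldehyde branch is 3 steps (10–12).

**Step 9 (closing the furanophane at C7–C8).** The ring is strained, so the allylchromium may oligomerise or attack through its CH2 terminus, and the catalyst has to control an intramolecular case. The fallback sets out from 11 and dearomatises before ring closure. Anodic methoxylation (graphite anode, Et4NOTs, 2,6-lutidine, MeOH, divided cell, 0 °C) turns the furan into the 2,5-dimethoxy-2,5-dihydrofuran alcohol F1 (ketal isomers). Dess–Martin oxidation gives the aldehyde F2. The same CrCl2/bis(oxazoline)/Mn/TMSCl allylation then closes an unstrained oxa-bridged ten-membered ring, the bis-ketal hydroxy ester F3. PPTS in wet acetone unmasks the Z-enedione, and the route is rejoined at 20 (Evans–Tishchenko half of step 13).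

**Step 13 (telescoped dearomatisation / Evans–Tishchenko / lactonisation).** The hindered, easily reduced epoxy aldehyde may be a poor hydride donor, residual divalent samarium can reduce the enedione, and acyl migration could send the lactone to C8. The fallback sets out from 14 and separates the events. Photooxygenation and Me2S give 20, which is isolated. Hydroxyl-directed reduction with Me4NBH(OAc)3 (MeCN/AcOH, −30 °C) gives the 1,3-anti diol ester F4. PPTS closes the 6,12-lactone to the hydroxy lactone F5. Pinnick oxidation of 18 (NaClO2, NaH2PO4, 2-methylbut-2-ene) gives the epoxy acid F6, and Yamaguchi esterification of F5 with F6 (2,4,6-trichlorobenzoyl chloride, Et3N, DMAP) comes back to the route at 22.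

**Step 14 (reagent-controlled C3 reduction).** The macrocycle may oppose the oxazaborolidine and give a poor ratio or the C3 epimer. The fallback sets out from 22 and uses substrate control plus inversion. Luche reduction (NaBH4, CeCl3·7H2O, MeOH, −78 °C) gives the substrate-preferred alcohol. If this is the (3R) epimer, (3aR,4R,6E,9R,10Z,11aR)-9-hydroxy-6,10-dimethyl-3-methylidene-2-oxo-2,3,3a,4,5,8,9,11a-octahydrocyclodeca[b]furan-4-yl (2S,3S)-2,3-dimethyloxirane-2-carboxylate F7, a Mitsunobu esterification with benzoic acid (PPh3, DIAD, toluene, 0 °C) inverts C3 and installs the benzoate in one operation, coming back to the route at 25.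

## Further compounds

F1 | step 9 | methyl (2Z)-2-(bromomethyl)-3-{5-[(2E)-5-hydroxy-3-methylpent-2-en-1-yl]-2,5-dimethoxy-4-methyl-2,5-dihydrofuran-2-yl}prop-2-enoate | COC(=O)/C(CBr)=C/C1(OC)C=C(C)C(OC)(C/C=C(\C)CCO)O1
F2 | step 9 | methyl (2Z)-2-(bromomethyl)-3-{2,5-dimethoxy-4-methyl-5-[(2E)-3-methyl-5-oxopent-2-en-1-yl]-2,5-dihydrofuran-2-yl}prop-2-enoate | COC(=O)/C(CBr)=C/C1(OC)C=C(C)C(OC)(C/C=C(\C)CC=O)O1
F3 | step 9 | methyl 2-[(3E,6R,7R)-6-hydroxy-1,8-dimethoxy-4,10-dimethyl-11-oxabicyclo[6.2.1]undeca-3,9-dien-7-yl]prop-2-enoate | C=C(C(=O)OC)[C@H]1C2(OC)C=C(C)C(OC)(O2)C/C=C(\C)C[C@H]1O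
F4 | step 13 | methyl 2-[(1R,2R,4E,8Z,10R)-2,10-dihydroxy-4,8-dimethyl-7-oxocyclodeca-4,8-dien-1-yl]prop-2-enoate | C=C(C(=O)OC)[C@H]1[C@H](O)/C=C(/C)C(=O)C/C=C(\C)C[C@H]1O
F5 | step 13 | (3aR,4R,6E,10Z,11aR)-4-hydroxy-6,10-dimethyl-3-methylidene-3a,4,5,8-tetrahydrocyclodeca[b]furan-2,9(3H,11aH)-dione | C=C1C(=O)O[C@@H]2/C=C(/C)C(=O)C/C=C(\C)C[C@@H](O)[C@@H]12
F6 | step 13 | (2S,3S)-2,3-dimethyloxirane-2-carboxylic acid | OC(=O)[C@@]1(C)O[C@H]1C
F7 | step 14 | (3aR,4R,6E,9R,10Z,11aR)-9-hydroxy-6,10-dimethyl-3-methylidene-2-oxo-2,3,3a,4,5,8,9,11a-octahydrocyclodeca[b]furan-4-yl (2S,3S)-2,3-dimethyloxirane-2-carboxylate | C=C1C(=O)O[C@@H]2/C=C(/C)[C@H](O)C/C=C(\C)C[C@@H](OC(=O)[C@@]3(C)O[C@H]3C)[C@@H]12
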